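**Retrosynthetic overview**

1. Locants follow ent-kaurane numbering: ring A = C1–C5/C10; C6 = free carboxyl on C5; C7 = lactone carbonyl on C8; C20 = lactone CH2 on C10; ring C = C8, C9, C11–C14; ring D = C8, C14, C13, C16, C15; C17 = methyl on C16.
2. Endgame: target ⇐ ester cleavage and acetylation ⇐ hydrogenation of a 16-methylene-15-ketone and of C11=C12 ⇐ allylic oxidation at C15 ⇐ ring D by Pd-mediated C8–C15 closure of the lactone ketene acetal onto a C13 isopropenyl group.
3. Key disconnection (ring C and the spiro δ-lactone together): C8–C9 by a ring-contracting Ireland–Claisen rearrangement of a cis-5-isopropenyl-6-alkenyl δ-valerolactone (allylic ester at C12–O), and C20–O by the carboxylate so released displacing a neopentyl tosylate.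
4. Enabling feature: the lactone carboxyl C7 sits on ring-C carbon C8, and C12 is an unfunctionalised CH2 in a 1,4 relationship to C8 in ring C, so a transient C11=C12 alkene plus a C12–O ester is the Claisen retron; C20 hangs on quaternary C10 (no β-hydrogen) five atoms from the carboxylate oxygen.
5. Fragments and ring order: ring A by Robinson annulation, CBS reduction (C1) and silicon-tethered radical cyclization (C10, C5); temporary δ-valerolactone by catalytic asymmetric allylboration (C12, C13); then ring C + spirolactone (key step); then ring D.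

Key step: step 17

Remark on the chemistry: (R)-TRIP is assumed to direct allyl transfer in step 16 to the Re face of the enal, as in the accepted model for this catalyst; compounds 1, 4, 17 and 18 are taken as commercial. RA denotes the (1S,2R,6S)-6-(benzyloxy)-2-(tert-butoxycarbonyl)-3,3-dimethyl-1-{[(4-methylbenzenesulfonyl)oxy]methyl}cyclohexyl group (ring A of 16).

**Route**

Step 1
Reactants: 1 3-[(4-methoxybenzyl)oxy]propanal
Product: 2 (±)-5-[(4-methoxybenzyl)oxy]pent-1-en-3-ol
Conditions: CH2=CHMgBr, THF, −78 °C to 0 °C; aq. NH4Cl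
Reagents that add atoms: vinylmagnesium bromide, C=C[Mg]Br
Why: Grignard 1,2-addition to an unhindered aldehyde gives the racemic allylic alcohol, whose stereocentre is removed in the next step.

Step 2
Reactants: 2 (±)-5-[(4-methoxybenzyl)oxy]pent-1-en-3-ol
Product: 3 5-[(4-methoxybenzyl)oxy]pent-1-en-3-one
Conditions: Dess–Martin periodinane, NaHCO3, CH2Cl2, 0 °C; used crude
Reagents that add atoms: none
Why: Dess–Martin oxidation of a secondary allylic alcohol gives the vinyl ketone under buffered, non-basic conditions that should avoid β-elimination of the PMB ether and polymerisation.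

Step 3
Reactants: 4 3-methyl-2-oxobutanoic acid
Product: 5 tert-butyl 3-methyl-2-oxobutanoate
Conditions: tert-butyl 2,2,2-trichloroacetimidate, BF3·OEt2 (cat.), CH2Cl2/cyclohexane, rt
Reagents that add atoms: tert-butyl 2,2,2-trichloroacetimidate, CC(C)(C)OC(=N)C(Cl)(Cl)Cl
Why: acid-catalysed O-alkylation of the acid by the trichloroacetimidate is a standard tert-butyl esterification that leaves the ketone alone; the tert-butyl ester is chosen because it should resist lactonization onto the later C20 hydroxyl and is cleaved last by acid.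

Step 4
Reactants: 3 5-[(4-methoxybenzyl)oxy]pent-1-en-3-one; 5 tert-butyl 3-methyl-2-oxobutanoate
Product: 7 tert-butyl 2-{[(4-methoxybenzyl)oxy]methyl}-6,6-dimethyl-3-oxocyclohex-1-ene-1-carboxylate, via diketo ester 6 (not isolated)
Conditions: DBU (10 mol%), MeCN, 0 °C to rt; then pyrrolidine (30 mol%), AcOH, PhMe, 60 °C
Reagents that add atoms: none
Why: Robinson annulation in which the tertiary enol carbon of the α-keto ester adds to the vinyl ketone (Michael addition, creating the gem-dimethyl carbon C4) and the only enolizable position that can close a six-membered ring (C10) then condenses with the α-keto ester carbonyl (C5) by enamine aldol condensation, giving ring A as an achiral tetrasubstituted enone ester.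

Step 5
Reactants: 7 tert-butyl 2-{[(4-methoxybenzyl)oxy]methyl}-6,6-dimethyl-3-oxocyclohex-1-ene-1-carboxylate
Product: 8 tert-butyl (3S)-3-hydroxy-2-{[(4-methoxybenzyl)oxy]methyl}-6,6-dimethylcyclohex-1-ene-1-carboxylate
Conditions: (R)-2-methyl-CBS-oxazaborolidine (15 mol%), BH3·SMe2, THF, −30 °C
Reagents that add atoms: none
Why: Corey–Bakshi–Shibata reduction of an α-substituted cyclohexenone, in which the catalyst binds the carbonyl anti to the fully substituted alkenyl flank and delivers hydride to one face, which with the (R)-catalyst should set the (S)-carbinol centre C1.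

Step 6
Reactants: 8 tert-butyl (3S)-3-hydroxy-2-{[(4-methoxybenzyl)oxy]methyl}-6,6-dimethylcyclohex-1-ene-1-carboxylate
Product: 9 tert-butyl (3S)-3-{[(bromomethyl)dimethylsilyl]oxy}-2-{[(4-methoxybenzyl)oxy]methyl}-6,6-dimethylcyclohex-1-ene-1-carboxylate
Conditions: BrCH2SiMe2Cl, Et3N, DMAP (cat.), CH2Cl2, 0 °C
Reagents that add atoms: (bromomethyl)chlorodimethylsilane, C[Si](C)(Cl)CBr
Why: O-silylation of the secondary allylic alcohol installs the radical tether that will deliver C20 to the same face as the C1 oxygen.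

Step 7
Reactants: 9 tert-butyl (3S)-3-{[(bromomethyl)dimethylsilyl]oxy}-2-{[(4-methoxybenzyl)oxy]methyl}-6,6-dimethylcyclohex-1-ene-1-carboxylate
Product: 11 tert-butyl (1R,2S,3S)-3-hydroxy-2-(hydroxymethyl)-2-{[(4-methoxybenzyl)oxy]methyl}-6,6-dimethylcyclohexane-1-carboxylate, via cyclic siloxane 10 (not isolated)
Conditions: Bu3SnH, AIBN, PhH, 80 °C (slow addition); then H2O2, KF, KHCO3, THF/MeOH, rt
Reagents that add atoms: hydrogen peroxide, OO
Why: silicon-tethered radical cyclization then Tamao oxidation, in which the nucleophilic α-silyl radical closes 5-exo onto C10 (β-carbon of the unsaturated ester, polarity-matched, cis to the C1 oxygen by the tether), the α-ester radical at C5 should take hydrogen from Bu3SnH on the face opposite the axial C20 and the axial C4 methyl, and C–Si oxidation with retention releases the cis-1,3-diol with C10 and C5 set.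

Step 8
Reactants: 11 tert-butyl (1R,2S,3S)-3-hydroxy-2-(hydroxymethyl)-2-{[(4-methoxybenzyl)oxy]methyl}-6,6-dimethylcyclohexane-1-carboxylate
Product: 12 tert-butyl (1R,2R,3S)-3-hydroxy-2-{[(4-methoxybenzyl)oxy]methyl}-6,6-dimethyl-2-{[(4-methylbenzenesulfonyl)oxy]methyl}cyclohexane-1-carboxylate
Conditions: TsCl, pyridine, CH2Cl2, 0 °C
Reagents that add atoms: p-toluenesulfonyl chloride, Cc1ccc(cc1)S(Cl)(=O)=O
Why: sulfonylation of the primary alcohol should outpace that of the hindered secondary one, installing at C20 the leaving group used in the key step.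

Step 9
Reactants: 12 tert-butyl (1R,2R,3S)-3-hydroxy-2-{[(4-methoxybenzyl)oxy]methyl}-6,6-dimethyl-2-{[(4-methylbenzenesulfonyl)oxy]methyl}cyclohexane-1-carboxylate
Product: 13 tert-butyl (1R,2R,3S)-3-(benzyloxy)-2-{[(4-methoxybenzyl)oxy]methyl}-6,6-dimethyl-2-{[(4-methylbenzenesulfonyl)oxy]methyl}cyclohexane-1-carboxylate
Conditions: 2-benzyloxy-1-methylpyridinium triflate, MgO, PhCF3, 83 °C
Reagents that add atoms: 2-benzyloxy-1-methylpyridinium triflate, C[n+]1ccccc1OCc1ccccc1.[O-]S(=O)(=O)C(F)(F)F
Why: neutral benzyl transfer from the pyridinium salt protects the C1 hydroxyl without forming an alkoxide, so the neighbouring tosylate cannot close to an oxetane and the PMB ether and tert-butyl ester should survive.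

Step 10
Reactants: 13 tert-butyl (1R,2R,3S)-3-(benzyloxy)-2-{[(4-methoxybenzyl)oxy]methyl}-6,6-dimethyl-2-{[(4-methylbenzenesulfonyl)oxy]methyl}cyclohexane-1-carboxylate
Product: 14 tert-butyl (1R,2R,3S)-3-(benzyloxy)-2-(hydroxymethyl)-6,6-dimethyl-2-{[(4-methylbenzenesulfonyl)oxy]methyl}cyclohexane-1-carboxylate
Conditions: DDQ, CH2Cl2/pH 7 buffer, 0 °C
Reagents that add atoms: none
Why: oxidative cleavage of the electron-rich PMB ether by DDQ (hydride abstraction then hydrolysis) leaves the benzyl ether, tosylate and ester untouched.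

Step 11
Reactants: 14 tert-butyl (1R,2R,3S)-3-(benzyloxy)-2-(hydroxymethyl)-6,6-dimethyl-2-{[(4-methylbenzenesulfonyl)oxy]methyl}cyclohexane-1-carboxylate
Product: 15 tert-butyl (1R,2R,3S)-3-(benzyloxy)-2-formyl-6,6-dimethyl-2-{[(4-methylbenzenesulfonyl)oxy]methyl}cyclohexane-1-carboxylate
Conditions: Dess–Martin periodinane, NaHCO3, CH2Cl2, 0 °C to rt (directly after step 10)
Reagents that add atoms: none
Why: Dess–Martin oxidation of the neopentyl primary alcohol under neutral conditions gives the non-enolizable C9 aldehyde before the free hydroxyl can attack the tosylate or the ester.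

Step 12
Reactants: 15 tert-butyl (1R,2R,3S)-3-(benzyloxy)-2-formyl-6,6-dimethyl-2-{[(4-methylbenzenesulfonyl)oxy]methyl}cyclohexane-1-carboxylate
Product: 16 tert-butyl (1R,2S,3S)-3-(benzyloxy)-6,6-dimethyl-2-{[(4-methylbenzenesulfonyl)oxy]methyl}-2-[(1E)-3-oxoprop-1-en-1-yl]cyclohexane-1-carboxylate
Conditions: Ph3P=CHCHO, PhMe, 80 °C
Reagents that add atoms: (triphenylphosphoranylidene)acetaldehyde, O=CC=P(c1ccccc1)(c1ccccc1)c1ccccc1
Why: Wittig olefination with the stabilized formylmethylene ylide should give the (E)-enal (C9=C11, C12 aldehyde), and the aldehyde has no α-hydrogen so no epimerization or aldol side reaction is possible.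

Step 13
Reactants: 17 2-methylbut-3-en-2-ol; 18 triethyl orthoacetate
Product: 19 ethyl 5-methylhex-4-enoate
Conditions: EtCO2H (cat.), 140 °C, distil off EtOH
Reagents that add atoms: none
Why: Johnson–Claisen rearrangement of the tertiary allylic alcohol through the mixed ketene acetal gives the γ,δ-unsaturated ester (C7, C8, C14, C13, C16 and its two methyl carbons).

Step 14
Reactants: 19 ethyl 5-methylhex-4-enoate
Product: 20 ethyl (4E)-6-hydroxy-5-methylhex-4-enoate
Conditions: SeO2 (0.3 equiv), t-BuOOH, CH2Cl2, rt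
Reagents that add atoms: tert-butyl hydroperoxide, CC(C)(C)OO
Why: selenium dioxide allylic oxidation (ene reaction then [2,3]-shift) hydroxylates the (E)-methyl group of a trisubstituted alkene selectively.

Step 15
Reactants: 20 ethyl (4E)-6-hydroxy-5-methylhex-4-enoate
Product: 21 ethyl (4E)-5-methyl-6-(4,4,5,5-tetramethyl-1,3,2-dioxaborolan-2-yl)hex-4-enoate
Conditions: B2pin2, [Pd(MeCN)4](BF4)2 (5 mol%), DMSO/MeOH, 50 °C
Reagents that add atoms: bis(pinacolato)diboron, CC1(C)OB(OC1(C)C)B1OC(C)(C)C(C)(C)O1
Why: palladium-catalysed substitution of the allylic hydroxyl by boron through an η3-allyl intermediate should give the linear (E)-allylboronate.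

Step 16
Reactants: 16 tert-butyl (1R,2S,3S)-3-(benzyloxy)-6,6-dimethyl-2-{[(4-methylbenzenesulfonyl)oxy]methyl}-2-[(1E)-3-oxoprop-1-en-1-yl]cyclohexane-1-carboxylate; 21 ethyl (4E)-5-methyl-6-(4,4,5,5-tetramethyl-1,3,2-dioxaborolan-2-yl)hex-4-enoate
Product: 23 (5R,6S)-6-[(E)-2-(RA)ethenyl]-5-(prop-1-en-2-yl)oxan-2-one, via hydroxy ester 22 (not isolated)
Conditions: (R)-TRIP phosphoric acid (5 mol%), 4 Å MS, PhMe, −30 °C to 0 °C; then PPTS (10 mol%), 50 °C
Reagents that add atoms: none
Why: chiral phosphoric acid-catalysed allylboration through a closed chair transition state, in which the (E)-boronate gives the anti adduct, the catalyst is expected to direct attack to the Re face of the enal (12S,13R), and acid-catalysed closure of the δ-hydroxy ester then gives the lactone with the alkenyl and isopropenyl groups cis.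

Step 17
Reactants: 23 (5R,6S)-6-[(E)-2-(RA)ethenyl]-5-(prop-1-en-2-yl)oxan-2-one
Product: 26 spirolactone tert-butyl ester with C1 benzyl ether and C11=C12 alkene and C13 isopropenyl (1S,5R,8S,9R,10S,13S), via silyl ketene acetal 24 (not isolated), via trimethylsilyl ester 25 (not isolated)
Conditions: LiN(SiMe3)2, Me3SiCl/Et3N, THF, −78 °C; solvent exchange to PhMe, 90 °C; then CsF, DMF, 70 °C
Reagents that add atoms: none
Why: LiN(SiMe3)2/Me3SiCl converts the lactone into the cyclic silyl ketene acetal 24, whose C8 terminus and the C9 terminus of the (E)-alkene are joined by a [3,3]-sigmatropic shift that breaks the allylic C12–O bond and contracts the δ-lactone to the cyclohexene ring C of silyl ester 25; fluoride then frees the C7 carboxylate, which displaces the tosylate at C20 by intramolecular SN2 to close the spiro δ-lactone. The closest known reaction type is the ring-contracting Ireland–Claisen rearrangement of 6-alkenyl δ-lactone ketene acetals to cyclohex-3-ene-1-carboxylic acids, followed by an ordinary carboxylate O-alkylation. Ring C closes by the sigmatropic ring contraction (six-membered carbocycle from six-membered lactone through a bicyclo[2.2.2]-like transition state) and the lactone closes 6-exo-tet. Because the ketene acetal double bond is held in the ring, only a boat-like transition state with the C12 alkenyl group folded over the lactone is accessible, so the C12 configuration is transferred suprafacially: the (E)-alkene places C10 cis to the carboxyl on C8 (8S,9R), the untouched C13 centre ends trans to C10 across ring C because its isopropenyl group was cis to the alkenyl group in 23, and the spiro centre C10 is already fixed. The step needs chemoselective enolization of the lactone (the only other α-hydrogen, at C5, lies between two quaternary carbons on a tert-butyl ester), a [3,3] shift faster than Cope rearrangement of the 1,5-diene (the ketene acetal rearranges at 90 °C), and substitution without elimination (C10 is quaternary, so the tosylate has no β-hydrogen and the carboxylate is held on the cis face five atoms away).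

Step 18
Reactants: 26 spirolactone tert-butyl ester with C1 benzyl ether and C11=C12 alkene and C13 isopropenyl
Product: 28 16-methylene bicyclo[3.2.1]octene spirolactone (C8–C15 bond formed; 1S,5R,8R,9S,10S,13S), via silyl ketene acetal 27 (not isolated)
Conditions: KN(SiMe3)2, t-BuMe2SiCl, THF, −78 °C; then Pd(OAc)2 (1.0 equiv), AcOH (0.5 equiv), DMSO, air, 45 °C
Reagents that add atoms: none
Why: oxidative cyclization of a lactone silyl ketene acetal onto a 1,1-disubstituted alkene mediated by divalent palladium (palladium enolate, 5-exo insertion joining C8 to the terminal carbon of the isopropenyl group, β-hydride elimination toward the methyl group), where the two-carbon bridge can only form on the ring-C face that carries the C13 substituent, which fixes the quaternary centre C8.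

Step 19
Reactants: 28 16-methylene bicyclo[3.2.1]octene spirolactone
Product: 29 15-hydroxy-16-methylene spirolactone (hydroxyl expected exo)
Conditions: SeO2 (0.5 equiv), t-BuOOH, CH2Cl2, rt
Reagents that add atoms: tert-butyl hydroperoxide, CC(C)(C)OO
Why: selenium dioxide allylic hydroxylation of the 1,1-disubstituted alkene at its only usable allylic position C15 (the other is the bridgehead C13), expected from the open exo face, with the new carbinol centre removed in the next step.

Step 20
Reactants: 29 15-hydroxy-16-methylene spirolactone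
Product: 30 16-methylene-15-oxo spirolactone (1S,5R,8S,9S,10S,13S)
Conditions: Dess–Martin periodinane, NaHCO3, CH2Cl2, rt
Reagents that add atoms: none
Why: Dess–Martin oxidation of the allylic alcohol gives the α-methylene cyclopentanone without touching the other groups.

Step 21
Reactants: 30 16-methylene-15-oxo spirolactone
Product: 31 tert-butyl ester of the 1-hydroxy target skeleton (1S,5R,8S,9S,10S,13R,16R)
Conditions: H2 (1 atm), Pd(OH)2/C, EtOAc, rt
Reagents that add atoms: none
Why: heterogeneous hydrogenation saturates C11=C12 and the exocyclic enone and cleaves the benzyl ether, and hydrogen should add to C16 from the exposed exo face of the bicyclo[3.2.1]octane (away from the three-carbon bridge), placing the C17 methyl endo as required.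

Step 22
Reactants: 31 tert-butyl ester of the 1-hydroxy target skeleton
Product: 32 tert-butyl ester of the target (1-acetate)
Conditions: Ac2O, pyridine, DMAP (cat.), CH2Cl2, rt
Reagents that add atoms: acetic anhydride, CC(=O)OC(C)=O
Why: DMAP-catalysed acylation of the equatorial secondary C1 hydroxyl is routine and the other groups are inert to it.

Step 23
Reactants: 32 tert-butyl ester of the target (1-acetate)
Product: 33 target acid (1S,5R,8S,9S,10S,13R,16R)
Conditions: CF3CO2H/CH2Cl2 (1:4), 0 °C to rt
Reagents that add atoms: none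
Why: acidolysis of the tert-butyl ester (loss of isobutene) frees the C6 carboxylic acid while the acetate, the β-keto lactone and the ketone are stable to acid.

**Compound list**

1 | 3-[(4-methoxybenzyl)oxy]propanal | O=CCCOCc1ccc(OC)cc1 | starting material
2 | (±)-5-[(4-methoxybenzyl)oxy]pent-1-en-3-ol (racemic) | C=CC(O)CCOCc1ccc(OC)cc1 | intermediate
3 | 5-[(4-methoxybenzyl)oxy]pent-1-en-3-one | C=CC(=O)CCOCc1ccc(OC)cc1 | intermediate
4 | 3-methyl-2-oxobutanoic acid | CC(C)C(=O)C(=O)O | starting material
5 | tert-butyl 3-methyl-2-oxobutanoate | CC(C)C(=O)C(=O)OC(C)(C)C | intermediate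
6 | tert-butyl 8-[(4-methoxybenzyl)oxy]-3,3-dimethyl-2,6-dioxooctanoate | CC(C)(C)OC(=O)C(=O)C(C)(C)CCC(=O)CCOCc1ccc(OC)cc1 | intermediate
7 | tert-butyl 2-{[(4-methoxybenzyl)oxy]methyl}-6,6-dimethyl-3-oxocyclohex-1-ene-1-carboxylate | O=C1CCC(C)(C)C(C(=O)OC(C)(C)C)=C1COCc1ccc(OC)cc1 | intermediate
8 | tert-butyl (3S)-3-hydroxy-2-{[(4-methoxybenzyl)oxy]methyl}-6,6-dimethylcyclohex-1-ene-1-carboxylate | O[C@H]1CCC(C)(C)C(C(=O)OC(C)(C)C)=C1COCc1ccc(OC)cc1 | intermediate
9 | tert-butyl (3S)-3-{[(bromomethyl)dimethylsilyl]oxy}-2-{[(4-methoxybenzyl)oxy]methyl}-6,6-dimethylcyclohex-1-ene-1-carboxylate | BrC[Si](C)(C)O[C@H]1CCC(C)(C)C(C(=O)OC(C)(C)C)=C1COCc1ccc(OC)cc1 | intermediate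
10 | cis-fused cyclic siloxane (C1–O–SiMe2–CH2–C10 ring; CH2OPMB trans to the C1 oxygen; H5 trans to C20) | C[Si]1(C)C[C@@]2(COCc3ccc(OC)cc3)[C@@H](O1)CCC(C)(C)[C@H]2C(=O)OC(C)(C)C | intermediate
11 | tert-butyl (1R,2S,3S)-3-hydroxy-2-(hydroxymethyl)-2-{[(4-methoxybenzyl)oxy]methyl}-6,6-dimethylcyclohexane-1-carboxylate | O[C@H]1CCC(C)(C)[C@@H](C(=O)OC(C)(C)C)[C@]1(CO)COCc1ccc(OC)cc1 | intermediate
12 | tert-butyl (1R,2R,3S)-3-hydroxy-2-{[(4-methoxybenzyl)oxy]methyl}-6,6-dimethyl-2-{[(4-methylbenzenesulfonyl)oxy]methyl}cyclohexane-1-carboxylate | O[C@H]1CCC(C)(C)[C@@H](C(=O)OC(C)(C)C)[C@]1(COS(=O)(=O)c1ccc(C)cc1)COCc1ccc(OC)cc1 | intermediate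
13 | tert-butyl (1R,2R,3S)-3-(benzyloxy)-2-{[(4-methoxybenzyl)oxy]methyl}-6,6-dimethyl-2-{[(4-methylbenzenesulfonyl)oxy]methyl}cyclohexane-1-carboxylate | c1ccccc1CO[C@H]1CCC(C)(C)[C@@H](C(=O)OC(C)(C)C)[C@]1(COS(=O)(=O)c1ccc(C)cc1)COCc1ccc(OC)cc1 | intermediate
14 | tert-butyl (1R,2R,3S)-3-(benzyloxy)-2-(hydroxymethyl)-6,6-dimethyl-2-{[(4-methylbenzenesulfonyl)oxy]methyl}cyclohexane-1-carboxylate | c1ccccc1CO[C@H]1CCC(C)(C)[C@@H](C(=O)OC(C)(C)C)[C@]1(COS(=O)(=O)c1ccc(C)cc1)CO | intermediate
15 | tert-butyl (1R,2R,3S)-3-(benzyloxy)-2-formyl-6,6-dimethyl-2-{[(4-methylbenzenesulfonyl)oxy]methyl}cyclohexane-1-carboxylate | c1ccccc1CO[C@H]1CCC(C)(C)[C@@H](C(=O)OC(C)(C)C)[C@]1(COS(=O)(=O)c1ccc(C)cc1)C=O | intermediate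
16 | tert-butyl (1R,2S,3S)-3-(benzyloxy)-6,6-dimethyl-2-{[(4-methylbenzenesulfonyl)oxy]methyl}-2-[(1E)-3-oxoprop-1-en-1-yl]cyclohexane-1-carboxylate | c1ccccc1CO[C@H]1CCC(C)(C)[C@@H](C(=O)OC(C)(C)C)[C@]1(COS(=O)(=O)c1ccc(C)cc1)/C=C/C=O | intermediate
17 | 2-methylbut-3-en-2-ol | CC(C)(O)C=C | starting material
18 | triethyl orthoacetate | CCOC(C)(OCC)OCC | starting material
19 | ethyl 5-methylhex-4-enoate | CCOC(=O)CCC=C(C)C | intermediate
20 | ethyl (4E)-6-hydroxy-5-methylhex-4-enoate | CCOC(=O)CC/C=C(C)/CO | intermediate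
21 | ethyl (4E)-5-methyl-6-(4,4,5,5-tetramethyl-1,3,2-dioxaborolan-2-yl)hex-4-enoate | CCOC(=O)CC/C=C(C)/CB1OC(C)(C)C(C)(C)O1 | intermediate
22 | ethyl (4R,5S,6E)-5-hydroxy-4-(prop-1-en-2-yl)-7-(RA)hept-6-enoate | c1ccccc1CO[C@H]1CCC(C)(C)[C@@H](C(=O)OC(C)(C)C)[C@]1(COS(=O)(=O)c1ccc(C)cc1)/C=C/[C@H](O)[C@H](CCC(=O)OCC)C(C)=C | intermediate
23 | (5R,6S)-6-[(E)-2-(RA)ethenyl]-5-(prop-1-en-2-yl)oxan-2-one (alkenyl and isopropenyl cis) | c1ccccc1CO[C@H]1CCC(C)(C)[C@@H](C(=O)OC(C)(C)C)[C@]1(COS(=O)(=O)c1ccc(C)cc1)/C=C/[C@@H]1OC(=O)CC[C@@H]1C(C)=C | intermediate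
24 | trimethylsilyl ketene acetal of 23 (6-trimethylsilyloxy-3,4-dihydro-2H-pyran) | c1ccccc1CO[C@H]1CCC(C)(C)[C@@H](C(=O)OC(C)(C)C)[C@]1(COS(=O)(=O)c1ccc(C)cc1)/C=C/[C@@H]1OC(O[Si](C)(C)C)=CC[C@@H]1C(C)=C | intermediate
25 | trimethylsilyl (1S,2R,5S)-2-(RA)-5-(prop-1-en-2-yl)cyclohex-3-ene-1-carboxylate | c1ccccc1CO[C@H]1CCC(C)(C)[C@@H](C(=O)OC(C)(C)C)[C@]1(COS(=O)(=O)c1ccc(C)cc1)[C@@H]1C=C[C@@H](C(C)=C)C[C@@H]1C(=O)O[Si](C)(C)C | intermediate
26 | spirolactone: 7,20-lactone cis-fused to cyclohexene ring C (C11=C12), C13 isopropenyl, C1 benzyl ether, C6 tert-butyl ester (1S,5R,8S,9R,10S,13S) | c1ccccc1CO[C@H]1CCC(C)(C)[C@@H](C(=O)OC(C)(C)C)[C@@]12COC(=O)[C@H]1C[C@@H](C=C[C@H]12)C(C)=C | intermediate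
27 | tert-butyldimethylsilyl ketene acetal of 26 (C7(OSi)=C8) | c1ccccc1CO[C@H]1CCC(C)(C)[C@@H](C(=O)OC(C)(C)C)[C@@]12COC(O[Si](C)(C)C(C)(C)C)=C1C[C@@H](C=C[C@H]12)C(C)=C | intermediate
28 | 16-methylene bicyclo[3.2.1]octene spirolactone: ring D closed, C15 methylene, C11=C12 alkene, C1 benzyl ether, C6 tert-butyl ester (1S,5R,8R,9S,10S,13S) | c1ccccc1CO[C@H]1CCC(C)(C)[C@@H](C(=O)OC(C)(C)C)[C@@]12COC(=O)[C@@]13C[C@@H](C=C[C@H]12)C(=C)C3 | intermediate
29 | 15-exo-hydroxy derivative of 28 | c1ccccc1CO[C@H]1CCC(C)(C)[C@@H](C(=O)OC(C)(C)C)[C@@]12COC(=O)[C@@]13C[C@@H](C=C[C@H]12)C(=C)[C@@H]3O | intermediate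
30 | 16-methylene-15-oxo spirolactone (1S,5R,8S,9S,10S,13S) | c1ccccc1CO[C@H]1CCC(C)(C)[C@@H](C(=O)OC(C)(C)C)[C@@]12COC(=O)[C@@]13C[C@@H](C=C[C@H]12)C(=C)C3=O | intermediate
31 | tert-butyl ester of the 1-hydroxy target skeleton: 1-hydroxy-16-methyl-15-oxo-7,20-lactone (1S,5R,8S,9S,10S,13R,16R) | O[C@H]1CCC(C)(C)[C@@H](C(=O)OC(C)(C)C)[C@@]12COC(=O)[C@@]13C[C@@H](CC[C@H]12)[C@@H](C)C3=O | intermediate
32 | tert-butyl ester of the target (1-acetate) | CC(=O)O[C@H]1CCC(C)(C)[C@@H](C(=O)OC(C)(C)C)[C@@]12COC(=O)[C@@]13C[C@@H](CC[C@H]12)[C@@H](C)C3=O | intermediate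
33 | target: 1-acetoxy-16-methyl-15-oxo-6,7-seco-ent-kauran-7,20-olid-6-oic acid (1S,5R,8S,9S,10S,13R,16R) | CC(=O)O[C@H]1CCC(C)(C)[C@@H](C(=O)O)[C@@]12COC(=O)[C@@]13C[C@@H](CC[C@H]12)[C@@H](C)C3=O | target

**Step count**

Total: 23 steps. Longest linear sequence: 19 steps (steps 1, 2, 4–12, 16–23).

**Steps most likely to fail, with fallbacks**

Step 17. The [3,3] shift has to pass a crowded boat transition state next to the quaternary C10, and the carboxylate then has to attack a neopentyl carbon; the second event may be too slow, so that the free carboxylate is protonated on work-up or fluoride attacks the sulfonate instead. The fallback makes the lactone C–O bond by acylation instead of alkylation. It sets out from 23: the Ireland–Claisen stage alone (LiN(SiMe3)2, Me3SiCl/Et3N, then PhMe, 90 °C, aqueous work-up) gives the cyclohexenecarboxylic acid F1; Mg in MeOH cleaves the S–O bond of the tosylate to give the hydroxy acid F2; mixed-anhydride lactonization (2,4,6-trichlorobenzoyl chloride, Et3N, then DMAP, PhMe) closes the δ-lactone and returns to the route at 26.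

Step 18. The ketene acetal may be protodesilylated before insertion, or divalent palladium may engage the C11=C12 alkene or give allylic oxidation products instead of closing the hindered C8–C15 bond. The fallback replaces the oxidative cyclization by an enolate alkylation. It sets out from 26: ene-type chlorination of the isopropenyl group (Ca(OCl)2, solid CO2, CH2Cl2/H2O, 0 °C) gives the allylic chloride F3; KN(SiMe3)2 in THF (−78 °C to 0 °C) then forms the lactone enolate, which displaces the allylic chloride in a 5-exo-tet closure and returns to the route at 28.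

Step 16. Facial control by the catalyst may be poor with this hindered, heavily functionalised enal, or the anti preference may erode with the β-methyl, γ-alkyl boronate, giving a mixture of lactone diastereomers. The fallback changes the allyl metal and the source of asymmetry. It sets out from 20 and 16: Appel bromination of 20 (CBr4, PPh3, CH2Cl2, 0 °C) gives the allylic bromide F4; catalytic asymmetric Nozaki–Hiyama–Kishi allylation of 16 (CrCl3 10 mol%, Mn, Me3SiCl, Et3N, a chiral oxazoline sulfonamide ligand, THF), in which the γ-substituted allylchromium species of trivalent chromium adds anti through a chair transition state, gives hydroxy ester 22 after desilylation; PPTS then closes the lactone and returns to the route at 23.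

**Further compounds**

F1 | step 17 | (1S,2R,5S)-2-(RA)-5-(prop-1-en-2-yl)cyclohex-3-ene-1-carboxylic acid | c1ccccc1CO[C@H]1CCC(C)(C)[C@@H](C(=O)OC(C)(C)C)[C@]1(COS(=O)(=O)c1ccc(C)cc1)[C@@H]1C=C[C@@H](C(C)=C)C[C@@H]1C(=O)O
F2 | step 17 | hydroxy acid: F1 with CH2OH in place of the tosyloxymethyl group | c1ccccc1CO[C@H]1CCC(C)(C)[C@@H](C(=O)OC(C)(C)C)[C@]1(CO)[C@@H]1C=C[C@@H](C(C)=C)C[C@@H]1C(=O)O
F3 | step 18 | allylic chloride: 26 with a 3-chloroprop-1-en-2-yl group at C13 | c1ccccc1CO[C@H]1CCC(C)(C)[C@@H](C(=O)OC(C)(C)C)[C@@]12COC(=O)[C@H]1C[C@@H](C=C[C@H]12)C(=C)CCl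
F4 | step 16 | ethyl (4E)-6-bromo-5-methylhex-4-enoate | CCOC(=O)CC/C=C(C)/CBr
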